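One ratio ran through my reckoning: how fast open intermediate leaves by coupling with second intermediate, over how fast it leaves by pairing with itself. Starting material opens to open intermediate, dissolved partner turns into second intermediate, the two couple to target, target goes over to its isomer, and two open intermediate make homo product.

| flask | starting material | gas | temperature | time |
|---|---|---|---|---|
| Monday's | 1.5 M | 200 mM (held) | 25 °C | 2.0 h |
| Wednesday's | 1.5 M | 200 mM (held) | 50 °C | 2.0 h |

- which of the two there is more of at the end, counted by the starting material in each, Monday's (homo product / target)
- which of the two there is more of at the end, counted by the starting material in each, Wednesday's (homo product / target)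
- final target, as a percentage of the starting material charged, in Monday's
- final target, as a percentage of the starting material charged, in Wednesday's

- in percentages every species weighs as the starting material in it: one homo product or side product counts as two
- a step written with two of one species runs at k times the square of its concentration and takes two of it each time
- at the start none of partner is dissolved
- the list of constants is for 25 °C, to be carried to other temperatures by the activation energies and enthalpies

    starting material → open intermediate (k1 = 1.94 × 10⁻⁴ s⁻¹, Ea1 = 82.0 kJ mol⁻¹)
    starting material + target → side product (k2 = 6.82 × 10⁻⁵ L mol⁻¹ s⁻¹, Ea2 = 70.0 kJ mol⁻¹)
    target ⇌ isomer of the product (K3 = 2.02, k3 = 4.54 × 10⁻⁴ s⁻¹, Ea3 = 90.0 kJ mol⁻¹, ΔH3 = 52.0 kJ mol⁻¹)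
    open intermediate + second intermediate → target (k4 = 1.77 × 10⁻⁴ L mol⁻¹ s⁻¹, Ea4 = 71.0 kJ mol⁻¹)
    gas ⇌ partner, rate k5*(csat - [partner]) (k5 = 0.00644 s⁻¹, csat = 200 mM)
    partner → second intermediate (k6 = 1.08 × 10⁻⁴ s⁻¹, Ea6 = 93.0 kJ mol⁻¹)
    2 open intermediate → homo product (k7 = 1.15 × 10⁻⁴ L mol⁻¹ s⁻¹, Ea7 = 55.0 kJ mol⁻¹)
    (constants at 25 °C)

Each open intermediate meets the coupling constant times [second intermediate] on one side, and on the other the pairing constant times [open intermediate], counted double since each turn takes two. I solved the early end first. Partner fills in 1.79 min, faster than it drains, so both intermediates start by rising in proportion to time, and time cancels. What remains is the split, a selectivity factor: coupling constant times partner's conversion constant times saturation, over twice the pairing constant times the opening constant times the charge, 0.0571 for Monday's. At the late end, [open intermediate] falls while [second intermediate] climbs, so the split rises, and I took the early value as a floor for target plus isomer over homo product. Monday's starting material has a half-life of 0.99 h, shorter than the 2.0 h of the run, so that flask has left the early end by its reading and the early value stays a floor, not an estimate.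

For Wednesday's, the activation energies and a lower standing partner gave a floor of 0.102, but starting material there has a half-life of 0.0768 h, and how far the late end lifts the split I could not say. The equilibrium constant there is 10.2, so target keeps a small part of whatever couples, and my floor for Wednesday's target was 0.821%. I committed to homo product ahead in both flasks, and to no figure for Monday's target.

The forecast said homo product for Monday's and homo product for Wednesday's, with target at 1.6% (1.2% to 2.1%) and 3% (2.3% to 3.8%), reasoning that “the open intermediate mostly dimerises at both temperatures”. My floor for Wednesday's stood below its figure.

The simulation gave homo product 31.4% against target 1.54% in Monday's, and 65.2% against 3.07% in Wednesday's, so the forecast held.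

In Monday's flask the opening step was still running at the asked time, with 24.6% of starting material and 40.8% as open intermediate, and target plus isomer over homo product stood at 0.0893, above the split. In Wednesday's flask starting material stood at 0.0112% after 1.00 h, and the same ratio ended at 0.529, above its floor.

The neighbour like Monday's but charged with 0.60 M has a split of 0.143, larger by a factor of 2.50. Computed, its ratio was 0.224 against 0.0893 in Monday's, a factor of 2.50, with target at 2.22%.

The numbers of this flask are those of an exercise, and the outcome is calculated.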